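## Retrosynthetic overview

1. Target 16 ⇐ PMB ether 15 ⇐ vinyl oxirane 14: benzoate opens the oxirane at allylic C5 with inversion, which sets C5 and frees the C6 hydroxyl.
2. 14 ⇐ epoxy diol 12 ⇐ meso bis-epoxide 10: a chiral lithium amide converts one of the two enantiotopic oxiranes into the C2 carbinol and the C3=C4 alkene, fixing the absolute configuration.
3. 10 ⇐ diene 8: hydroxyl-directed double epoxidation (step 5, the key step). Both oxirane rings form in one operation on the CH2OH face, setting all four C–O stereocentres relative to C1.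
4. 8 ⇐ methyl benzoate 1 by Birch reduction, enolate hydroxylation, PMB protection and ester reduction.
5. Ring order: the carbocycle is the benzene ring of 1; the two oxiranes are formed together (step 5) and are consumed one each in steps 6 and 8.

Numbering used in all names: C1 = quaternary carbon (bears O and CH2O), C2 and C6 = its neighbours, C3=C4 = alkene of the target, C5 = second allylic carbon. Target = (1R,2R,5R,6S).

Assumption: the lithium amide of (S)-2-(pyrrolidin-1-ylmethyl)pyrrolidine opens 10 in the same spatial sense as it opens cyclohexene oxide (to (S)-cyclohex-2-enol); if the sense proves opposite, the (R)-diamine is used and nothing else changes.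

## Route

Step 1
Reactants: 1 methyl benzoate
Product: 3 methyl cyclohexa-2,5-diene-1-carboxylate, via sodium dienolate 2 (not isolated)
Conditions: Na (2.5 equiv), NH3(l)/THF, t-BuOH (1.5 equiv), −78 °C; then solid NH4Cl
Reagents that add atoms: none
Why: Birch reduction: the ester-stabilised radical anion is reduced at the ipso and para carbons to dienolate 2, and kinetic protonation of this cross-conjugated enolate at the alpha carbon by NH4Cl gives the unconjugated 2,5-diene (no stereocentre is formed).

Step 2
Reactants: 3 methyl cyclohexa-2,5-diene-1-carboxylate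
Product: 5 methyl 1-hydroxycyclohexa-2,5-diene-1-carboxylate, via potassium dienolate 4 (not isolated)
Conditions: KN(SiMe3)2 (1.1 equiv), THF, −78 °C; then 2-(phenylsulfonyl)-3-phenyloxaziridine (1.3 equiv), −78 °C; aq NH4Cl
Reagents that add atoms: 2-(phenylsulfonyl)-3-phenyloxaziridine, O=S(=O)(c1ccccc1)N1OC1c1ccccc1
Why: Davis oxaziridine hydroxylation of an ester enolate: like alkyl halides in Birch reductive alkylations the electrophilic oxygen enters at C1 of dienolate 4, and a two-electron oxygen-transfer reagent at −78 °C avoids the radical pathways that would aromatise the ring (C1 is prochiral, its two alkenes are enantiotopic).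

Step 3
Reactants: 5 methyl 1-hydroxycyclohexa-2,5-diene-1-carboxylate
Product: 7 methyl 1-[(4-methoxybenzyl)oxy]cyclohexa-2,5-diene-1-carboxylate, via sodium alkoxide 6 (not isolated)
Conditions: NaH (1.3 equiv), 4-methoxybenzyl chloride (1.3 equiv), Bu4NI (cat.), DMF, 0 °C → rt
Reagents that add atoms: 4-methoxybenzyl chloride, COc1ccc(CCl)cc1
Why: Williamson ether synthesis: the tertiary alkoxide 6 is alkylated by the activated benzylic halide under iodide catalysis, the ester has no alpha hydrogen to enolise, and basic conditions avoid the acid-triggered loss of water that would aromatise 5; the ether later keeps the tertiary oxygen from acting as a directing group and from Payne rearrangement.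

Step 4
Reactants: 7 methyl 1-[(4-methoxybenzyl)oxy]cyclohexa-2,5-diene-1-carboxylate
Product: 8 {1-[(4-methoxybenzyl)oxy]cyclohexa-2,5-dien-1-yl}methanol
Conditions: LiAlH4 (1.0 equiv), Et2O, 0 °C; Na2SO4·10H2O quench; Et3N-deactivated silica
Reagents that add atoms: none
Why: Hydride reduction of the ester: LiAlH4 reduces the alpha-alkoxy ester quickly at 0 °C while the isolated cis alkenes and the benzylic ether are inert, giving the free homoallylic alcohol needed to direct step 5.

Step 5
Reactants: 8 {1-[(4-methoxybenzyl)oxy]cyclohexa-2,5-dien-1-yl}methanol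
Product: 10 meso bis-epoxide {(2R,3R,5S,6S)-2,3:5,6-diepoxy-1-[(4-methoxybenzyl)oxy]cyclohexyl}methanol (both oxiranes cis to CH2OH), via racemic mono-epoxide 9 (not isolated)
Conditions: VO(acac)2 (5 mol %), t-BuOOH (2.6 equiv, in decane), CH2Cl2, 0 °C → rt
Reagents that add atoms: tert-butyl hydroperoxide, CC(C)(C)OO
Why: Hydroxyl-directed vanadium-catalysed epoxidation used twice in one pot: the primary alkoxide bound to the vanadium tert-butylperoxide delivers oxygen to each of the two enantiotopic homoallylic cis alkenes on its own face, which is also the face anti to the allylic ether oxygen, so both oxirane rings form in one operation and four stereocentres (2R,3R,5S,6S) are set relative to C1 as the Cs-symmetric bis-epoxide.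

Step 6
Reactants: 10 meso bis-epoxide
Product: 12 (1S,2R,5S,6S)-5,6-epoxy-1-(hydroxymethyl)-1-[(4-methoxybenzyl)oxy]cyclohex-3-en-2-ol, via lithium alkoxide 11 (not isolated)
Conditions: (S)-2-(pyrrolidin-1-ylmethyl)pyrrolidine (3.0 equiv), n-BuLi (3.0 equiv), THF, 0 °C; add 10, 0 °C → rt; aq NH4Cl
Reagents that add atoms: none
Why: Enantioselective lithium amide rearrangement of a meso epoxide to an allylic alcohol (syn beta-elimination): after the first equivalent forms alkoxide 11, the chiral amide removes the C4 hydrogen syn to the oxiranes while breaking the C3–O bond of only one of the two enantiotopic oxiranes, which fixes the absolute configuration (C2 R, C1 now stereogenic) and leaves the other oxirane untouched because it has no beta hydrogen left.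

Step 7
Reactants: 12 epoxy diol
Product: 14 (1S,2R,5S,6S)-1-[(benzoyloxy)methyl]-5,6-epoxy-1-[(4-methoxybenzyl)oxy]cyclohex-3-en-2-yl benzoate, via primary monobenzoate 13 (not isolated)
Conditions: Bz2O (2.5 equiv), Et3N (4 equiv), DMAP (10 mol %), CH2Cl2, 0 °C → rt
Reagents that add atoms: benzoic anhydride, O=C(OC(=O)c1ccccc1)c1ccccc1
Why: DMAP-catalysed acylation: the primary and then the secondary allylic hydroxyl are benzoylated without touching any stereocentre, the tertiary oxygen is masked, and a chloride-free acyl donor keeps the vinyl oxirane intact.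

Step 8
Reactants: 14 dibenzoate vinyl oxirane
Product: 15 (1R,2R,5R,6S)-1-[(benzoyloxy)methyl]-6-hydroxy-1-[(4-methoxybenzyl)oxy]cyclohex-3-ene-2,5-diyl dibenzoate
Conditions: PhCO2H (4 equiv), PhCO2Na (1 equiv), DMF, 70 °C
Reagents that add atoms: benzoic acid, OC(=O)c1ccccc1
Why: SN2 opening of a vinyl epoxide by a carboxylate in a benzoic acid buffer: benzoate attacks the allylic, electronically activated C5 (C6 is neopentyl-like) anti to the oxirane oxygen, so C5 is inverted to R with the new benzoate trans to the C6 hydroxyl, which keeps its configuration, and the weakly acidic medium suppresses acyl migration.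

Step 9
Reactants: 15 PMB-protected tribenzoate
Product: 16 (1R,2R,5R,6S)-1-[(benzoyloxy)methyl]-1,6-dihydroxycyclohex-3-ene-2,5-diyl dibenzoate (target, CNP0128482.2)
Conditions: DDQ (1.5 equiv), CH2Cl2/pH 7 phosphate buffer (10:1), 0 °C → rt
Reagents that add atoms: none
Why: Oxidative cleavage of a 4-methoxybenzyl ether: DDQ abstracts hydride from the electron-rich benzylic position, water traps the oxocarbenium ion and releases 4-methoxybenzaldehyde and the tertiary alcohol under neutral conditions that leave the three benzoates, the alkene and all four stereocentres unchanged.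

## Compound list

1 | methyl benzoate | COC(=O)c1ccccc1 | starting material
2 | sodium dienolate of methyl cyclohexa-2,5-diene-1-carboxylate | COC([O-])=C1C=CCC=C1.[Na+] | intermediate
3 | methyl cyclohexa-2,5-diene-1-carboxylate | COC(=O)C1C=CCC=C1 | intermediate
4 | potassium dienolate of methyl cyclohexa-2,5-diene-1-carboxylate | COC([O-])=C1C=CCC=C1.[K+] | intermediate
5 | methyl 1-hydroxycyclohexa-2,5-diene-1-carboxylate | COC(=O)C1(O)C=CCC=C1 | intermediate
6 | sodium alkoxide of 5 | COC(=O)C1([O-])C=CCC=C1.[Na+] | intermediate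
7 | methyl 1-[(4-methoxybenzyl)oxy]cyclohexa-2,5-diene-1-carboxylate | COC(=O)C1(OCc2ccc(OC)cc2)C=CCC=C1 | intermediate
8 | {1-[(4-methoxybenzyl)oxy]cyclohexa-2,5-dien-1-yl}methanol | OCC1(OCc2ccc(OC)cc2)C=CCC=C1 | intermediate
9 | racemic mono-epoxide, (1S*,2R*,3R*)-2,3-epoxide cis to CH2OH, 5,6-alkene intact (one enantiomer drawn) | OC[C@]1(OCc2ccc(OC)cc2)[C@@H]3O[C@@H]3CC=C1 | intermediate
10 | meso bis-epoxide {(2R,3R,5S,6S)-2,3:5,6-diepoxy-1-[(4-methoxybenzyl)oxy]cyclohexyl}methanol, both oxiranes cis to CH2OH | OC[C@]1(OCc2ccc(OC)cc2)[C@@H]3O[C@@H]3C[C@@H]4O[C@H]14 | intermediate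
11 | lithium alkoxide of 10 | [Li+].[O-]C[C@]1(OCc2ccc(OC)cc2)[C@@H]3O[C@@H]3C[C@@H]4O[C@H]14 | intermediate
12 | (1S,2R,5S,6S)-5,6-epoxy-1-(hydroxymethyl)-1-[(4-methoxybenzyl)oxy]cyclohex-3-en-2-ol | OC[C@]1(OCc2ccc(OC)cc2)[C@H](O)C=C[C@@H]2O[C@H]12 | intermediate
13 | [(1S,2R,5S,6S)-5,6-epoxy-2-hydroxy-1-[(4-methoxybenzyl)oxy]cyclohex-3-en-1-yl]methyl benzoate | O=C(OC[C@]1(OCc2ccc(OC)cc2)[C@H](O)C=C[C@@H]2O[C@H]12)c1ccccc1 | intermediate
14 | (1S,2R,5S,6S)-1-[(benzoyloxy)methyl]-5,6-epoxy-1-[(4-methoxybenzyl)oxy]cyclohex-3-en-2-yl benzoate | O=C(OC[C@]1(OCc2ccc(OC)cc2)[C@H](OC(=O)c2ccccc2)C=C[C@@H]2O[C@H]12)c1ccccc1 | intermediate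
15 | (1R,2R,5R,6S)-1-[(benzoyloxy)methyl]-6-hydroxy-1-[(4-methoxybenzyl)oxy]cyclohex-3-ene-2,5-diyl dibenzoate | O=C(OC[C@]1(OCc2ccc(OC)cc2)[C@H](OC(=O)c2ccccc2)C=C[C@@H](OC(=O)c2ccccc2)[C@@H]1O)c1ccccc1 | intermediate
16 | (1R,2R,5R,6S)-1-[(benzoyloxy)methyl]-1,6-dihydroxycyclohex-3-ene-2,5-diyl dibenzoate | O=C(OC[C@]1(O)[C@H](OC(=O)c2ccccc2)C=C[C@@H](OC(=O)c2ccccc2)[C@@H]1O)c1ccccc1 | target

## Totals and risks

Total steps: 9. Longest linear sequence: 9 steps (1 → 16, fully linear).

**Step 6 (most likely to fail).** The amide may give low enantioselectivity on a substrate that carries an internal lithium alkoxide, or may add to the vinyl oxirane it creates. The fallback sets out from 10 and comes back at 14. Achiral LiNEt2 (THF, 0 °C) gives the racemic epoxy diol, that is 12 together with its enantiomer ent-12 F1. Bz2O (1.05 equiv) with 2,4,6-collidine at −40 °C benzoylates only the primary hydroxyl, giving 13 together with ent-13 F2. Immobilised Candida antarctica lipase B with vinyl benzoate in toluene at 40 °C then benzoylates the (2R)-alcohol 13 to 14 (large quaternary C1 against the medium vinyl arm, Kazlauskas rule) and leaves ent-13 F2 behind, which is removed on silica. The ceiling is 50 %.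

**Step 5.** The homoallylic direction is slower than allylic direction, and the bis-allylic tertiary ether 8 could ionise and aromatise at the Lewis-acidic vanadium centre. The fallback sets out from 8 and comes back at 10. n-BuLi and then CO2 (THF, −78 → 0 °C) turn 8 into lithium {1-[(4-methoxybenzyl)oxy]cyclohexa-2,5-dien-1-yl}methyl carbonate F3, and I2 closes the cis-fused six-membered cyclic iodo carbonate F4 (carbonate oxygen at C2 on the CH2O face, iodine at C3 anti). K2CO3 in MeOH cleaves the carbonate, and the freed C2 alkoxide displaces iodide to give mono-epoxide 9, isolated here. The same operations on 9 give the lithium carbonate F5, then the epoxy iodo carbonate F6, and then 10. Each oxirane is placed by a tethered cyclisation without Lewis acid or peroxide, at the cost of three more operations.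

**Step 2.** Dienolate 4 may be oxidised to methyl benzoate, or the alkoxide of 5 may add to the sulfonyl imine by-product. The fallback sets out from 3 and comes back at 8, bypassing steps 3 and 4. Potassium dienolate 4 (KN(SiMe3)2, THF, −78 °C) is quenched with dibenzoyl peroxide to give methyl 1-(benzoyloxy)cyclohexa-2,5-diene-1-carboxylate F7. LiAlH4 (Et2O, 0 °C) reduces both esters to 1-(hydroxymethyl)cyclohexa-2,5-dien-1-ol F8. 4-Methoxybenzaldehyde dimethyl acetal with pyridinium p-toluenesulfonate closes the spiro acetal 2-(4-methoxyphenyl)-1,3-dioxaspiro[4.5]deca-6,9-diene F9. i-Bu2AlH (CH2Cl2, −78 → 0 °C) opens the acetal with aluminium on the less hindered primary oxygen, so the 4-methoxybenzyl group stays on the tertiary oxygen, which is 8.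

## Further compounds

F1 | step 6 | ent-12, (1R,2S,5R,6R)-5,6-epoxy-1-(hydroxymethyl)-1-[(4-methoxybenzyl)oxy]cyclohex-3-en-2-ol | OC[C@@]1(OCc2ccc(OC)cc2)[C@@H](O)C=C[C@H]2O[C@@H]12
F2 | step 6 | ent-13, [(1R,2S,5R,6R)-5,6-epoxy-2-hydroxy-1-[(4-methoxybenzyl)oxy]cyclohex-3-en-1-yl]methyl benzoate | O=C(OC[C@@]1(OCc2ccc(OC)cc2)[C@@H](O)C=C[C@H]2O[C@@H]12)c1ccccc1
F3 | step 5 | lithium {1-[(4-methoxybenzyl)oxy]cyclohexa-2,5-dien-1-yl}methyl carbonate | [Li+].[O-]C(=O)OCC1(OCc2ccc(OC)cc2)C=CCC=C1
F4 | step 5 | racemic cis-fused cyclic iodo carbonate of 8 (carbonate O at C2 cis to CH2O, I at C3 trans to it, 5,6-alkene intact; one enantiomer drawn) | O=C1OC[C@@]2(OCc3ccc(OC)cc3)C=CC[C@H](I)[C@H]2O1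
F5 | step 5 | racemic lithium carbonate of 9 (2,3-oxirane cis to CH2O, 5,6-alkene intact; one enantiomer drawn) | [Li+].[O-]C(=O)OC[C@]1(OCc2ccc(OC)cc2)[C@@H]3O[C@@H]3CC=C1
F6 | step 5 | racemic cyclic iodo carbonate of 9 (2,3-oxirane and carbonate O at C6 cis to CH2O, I at C5 trans; one enantiomer drawn) | O=C1OC[C@]2(OCc3ccc(OC)cc3)[C@@H]3O[C@@H]3C[C@@H](I)[C@@H]2O1
F7 | step 2 | methyl 1-(benzoyloxy)cyclohexa-2,5-diene-1-carboxylate | COC(=O)C1(OC(=O)c2ccccc2)C=CCC=C1
F8 | step 2 | 1-(hydroxymethyl)cyclohexa-2,5-dien-1-ol | OCC1(O)C=CCC=C1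
F9 | step 2 | 2-(4-methoxyphenyl)-1,3-dioxaspiro[4.5]deca-6,9-diene (racemic at the acetal carbon) | COc1ccc(cc1)C1OCC2(O1)C=CCC=C2
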